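A direct plan would condense a β-keto ester with a naphthaldehyde to the aroyl acrylate A1, close the five-membered ring by a catalytic asymmetric Nazarov cyclisation to the indanone keto ester A2, insert one carbon by bromomethylation and radical ring expansion to the tetralone ester A3, and end with decarboxylation and debenzylation.
Its weakest steps would be three. The 4π closure would have to break the aromaticity of the aroyl ring in the pentadienyl cation, so it would be slow and its enantiocontrol uncertain. The radical one-carbon ring expansion would compete with plain reduction of the primary radical and with its attack on the nearby naphthalene. The ester hydrolysis and radical decarboxylation would spend two steps on removing a carbon that had been added only as an activating group.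

The cyclohexanone ring is read as the dearomatised half of a naphthalene-1,4-diol: C1–C4 and the C1 oxygen come from 2-methoxyfuran, fused to a 3,4-dioxygenated benzyne by [4+2] cycloaddition and ring opening. The innate regiochemistry puts the methoxy carbon (C1) peri to O8, the pattern that Friedel–Crafts closure cannot give; oxidation in methanol then masks C1 as a ketal and frees C4 as a ketone. The hindered naphthyl enters at flat sp2 C4 by cross-coupling of the enol triflate, and the stereocentre is set last by asymmetric hydrogenation, so no 4π closure onto an aroyl ring, no radical ring expansion and no carbon-deleting steps remain.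

Key step: step 2

Remark: locants in the names of 6–11, 17 and 18 follow the naphtho[1,2-d][1,3]dioxole skeleton, in which C9, C8, C7, C6, C5a and C9a are C1, C2, C3, C4, C4a and C8a of the tetralone.
Remark: the sense of induction of the iridium catalyst in step 10 cannot be predicted with certainty, so the ligand antipode that gives the 6S centre is assumed to be used.

Step 1
Reactants: 1 2,2-dimethyl-1,3-benzodioxole
Product: 2 5-bromo-2,2-dimethyl-1,3-benzodioxole
Conditions: NBS (1.05 equiv), MeCN, 0 °C to rt
Reagents that add atoms: N-bromosuccinimide, O=C1CCC(=O)N1Br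
Why: Electrophilic aromatic bromination of the benzodioxole should go para to a ring oxygen (C5), which leaves H4 flanked by oxygen and bromine for the aryne generation.

Step 2
Reactants: 2 5-bromo-2,2-dimethyl-1,3-benzodioxole; 3 2-methoxyfuran
Product: 7 9-methoxy-2,2-dimethylnaphtho[1,2-d][1,3]dioxol-6-ol, via aryllithium 4 (not isolated), via aryne 5 (not isolated), via cycloadduct 6 (not isolated)
Conditions: LiN(i-Pr)2 (1.3 equiv), 2-methoxyfuran (3 equiv), THF, −78 °C to rt; then CF3CO2H (cat.), CH2Cl2, 0 °C
Reagents that add atoms: 2-methoxyfuran (3), COc1ccco1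
Why: LiN(i-Pr)2 removes the proton between the ring oxygen and bromine of 2, loss of LiBr from 4 gives aryne 5, and an asynchronous [4+2] cycloaddition with 2-methoxyfuran gives the bridged ketal 6, which ionises at its methoxy-bearing bridgehead under trace acid and aromatises to naphthol 7. The closest known reaction type is the aryne–furan Diels–Alder reaction of 3-alkoxybenzynes with 2-alkoxyfurans followed by ring opening to 4,5-dialkoxy-1-naphthols. The carbocycle C5a–C6–C7–C8–C9–C9a is closed in the [4+2] mode, with both C5a–C6 and C9a–C9 formed in one operation. The two bridgehead stereocentres of racemic 6 are not controlled and need not be, because both become sp2 on ring opening. The step needs head-to-head regioselectivity, which the substrate secures: the oxygen on C3a of 5 makes the remote aryne carbon the electrophilic terminus and the methoxy group makes C5 of the furan the nucleophilic terminus, so the methoxy-bearing carbon ends peri to the dioxole oxygen. Ring opening in the wrong direction is excluded because only the ketal carbon can carry the oxocarbenium ion.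

Step 3
Reactants: 7 9-methoxy-2,2-dimethylnaphtho[1,2-d][1,3]dioxol-6-ol
Product: 8 9,9-dimethoxy-2,2-dimethylnaphtho[1,2-d][1,3]dioxol-6(9H)-one
Conditions: PhI(OAc)2 (1.1 equiv), MeOH, 0 °C; NaHCO3 work-up
Reagents that add atoms: methanol, CO
Why: Oxidative dearomatisation of a para-methoxyphenol with a hypervalent iodine reagent in methanol should trap the cationic intermediate at the methoxy-bearing carbon and give the quinone monoketal, in which C9 is masked and C6 is a free enone carbonyl.

Step 4
Reactants: 8 9,9-dimethoxy-2,2-dimethylnaphtho[1,2-d][1,3]dioxol-6(9H)-one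
Product: 9 9,9-dimethoxy-2,2-dimethyl-8,9-dihydronaphtho[1,2-d][1,3]dioxol-6(7H)-one
Conditions: H2 (1 atm), Rh/Al2O3 (5% Rh), EtOAc, rt
Reagents that add atoms: none
Why: Heterogeneous catalytic hydrogenation over rhodium on alumina should saturate the disubstituted enone C7=C8 under neutral conditions without hydrogenolysis of the benzylic ketal or reduction of the aryl ketone.

Step 5
Reactants: 9 9,9-dimethoxy-2,2-dimethyl-8,9-dihydronaphtho[1,2-d][1,3]dioxol-6(7H)-one
Product: 11 9,9-dimethoxy-2,2-dimethyl-8,9-dihydronaphtho[1,2-d][1,3]dioxol-6-yl trifluoromethanesulfonate, via potassium enolate 10 (not isolated)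
Conditions: KN(SiMe3)2 (1.1 equiv), THF, −78 °C; PhNTf2, −78 to 0 °C; Et3N-deactivated silica
Reagents that add atoms: N-phenylbis(trifluoromethanesulfonimide), O=S(=O)(N(c1ccccc1)S(=O)(=O)C(F)(F)F)C(F)(F)F
Why: Enolisation of the aryl ketone can only occur toward C7, and O-sulfonylation of the potassium enolate (enol triflate formation) under base leaves the acid-labile ketal untouched.

Step 6
Reactants: 12 5-methoxynaphthalen-1-ol
Product: 13 4-bromo-5-methoxynaphthalen-1-ol
Conditions: NBS (1.0 equiv), MeCN, −20 to 0 °C, dark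
Reagents that add atoms: N-bromosuccinimide, O=C1CCC(=O)N1Br
Why: Electrophilic aromatic bromination should take place in the ring of the free hydroxyl group at its para position C4, which is the carbon that later bears the tetralone.

Step 7
Reactants: 13 4-bromo-5-methoxynaphthalen-1-ol
Product: 14 1-bromo-8-methoxy-4-(methoxymethoxy)naphthalene
Conditions: MeOCH2Cl, i-Pr2NEt, CH2Cl2, 0 °C to rt
Reagents that add atoms: chloromethyl methyl ether, COCCl
Why: O-Alkylation of the naphthol (acetal protection) gives an ether that tolerates organolithium, palladium and hydrogenation conditions and falls off in the final acid step.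

Step 8
Reactants: 14 1-bromo-8-methoxy-4-(methoxymethoxy)naphthalene
Product: 16 2-[8-methoxy-4-(methoxymethoxy)naphthalen-1-yl]-4,4,5,5-tetramethyl-1,3,2-dioxaborolane, via naphthyllithium 15 (not isolated)
Conditions: n-BuLi (1.1 equiv), THF, −78 °C; 2-isopropoxy-4,4,5,5-tetramethyl-1,3,2-dioxaborolane, −78 °C to rt; aq NH4Cl
Reagents that add atoms: 2-isopropoxy-4,4,5,5-tetramethyl-1,3,2-dioxaborolane, CC(C)OB1OC(C)(C)C(C)(C)O1
Why: Bromine–lithium exchange is faster than any deprotonation at −78 °C, and borylation of the naphthyllithium with the isopropoxyborolane gives the pinacol boronate directly.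

Step 9
Reactants: 11 9,9-dimethoxy-2,2-dimethyl-8,9-dihydronaphtho[1,2-d][1,3]dioxol-6-yl trifluoromethanesulfonate; 16 2-[8-methoxy-4-(methoxymethoxy)naphthalen-1-yl]-4,4,5,5-tetramethyl-1,3,2-dioxaborolane
Product: 17 6-[8-methoxy-4-(methoxymethoxy)naphthalen-1-yl]-9,9-dimethoxy-2,2-dimethyl-8,9-dihydronaphtho[1,2-d][1,3]dioxole
Conditions: Pd(OAc)2 (5 mol %), 2-dicyclohexylphosphino-2',6'-dimethoxybiphenyl (10 mol %), K3PO4 (3 equiv), THF/H2O (10:1), degassed, 50 °C
Reagents that add atoms: none
Why: Suzuki–Miyaura coupling of the alkenyl triflate joins the two halves at an sp2 carbon, where the bulky electron-rich biarylphosphine should carry the peri-hindered boronate through transmetalation and the basic medium keeps the allylic ketal from losing methanol.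

Step 10
Reactants: 17 6-[8-methoxy-4-(methoxymethoxy)naphthalen-1-yl]-9,9-dimethoxy-2,2-dimethyl-8,9-dihydronaphtho[1,2-d][1,3]dioxole
Product: 18 (6S)-6-[8-methoxy-4-(methoxymethoxy)naphthalen-1-yl]-9,9-dimethoxy-2,2-dimethyl-6,7,8,9-tetrahydronaphtho[1,2-d][1,3]dioxole
Conditions: H2 (50 bar), [Ir(cod)(L)][B(C6H3(CF3)2)4] (2 mol %), L = 4-tert-butyl-2-[2-(diphenylphosphino)phenyl]-4,5-dihydrooxazole (the antipode that gives the 6S centre), K3PO4 (solid), CH2Cl2, rt
Reagents that add atoms: none
Why: Iridium-catalysed asymmetric hydrogenation of an unfunctionalised trisubstituted 1-aryl-3,4-dihydronaphthalene-type alkene should set C6 by catalyst control, the chiral P,N ligand telling apart the two faces of C6=C7, while solid phosphate buffers the acidic iridium hydrides so that the ketal survives.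

Step 11
Reactants: 18 (6S)-6-[8-methoxy-4-(methoxymethoxy)naphthalen-1-yl]-9,9-dimethoxy-2,2-dimethyl-6,7,8,9-tetrahydronaphtho[1,2-d][1,3]dioxole
Product: 19 (4S)-7,8-dihydroxy-4-(4-hydroxy-8-methoxynaphthalen-1-yl)-3,4-dihydronaphthalen-1(2H)-one
Conditions: 3 M aq HCl, MeOH/THF, 50 °C, argon
Reagents that add atoms: water, O
Why: Acid-catalysed hydrolysis and transketalisation should cleave the dimethyl ketal, the methoxymethyl ether and the catechol acetonide in one operation, while the aryl methyl ether and the C–H stereocentre, which has no leaving group and is not enolisable, stay intact.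

**Compound list**

1 | 2,2-dimethyl-1,3-benzodioxole | CC1(C)Oc2ccccc2O1 | starting material
2 | 5-bromo-2,2-dimethyl-1,3-benzodioxole | CC1(C)Oc2ccc(Br)cc2O1 | intermediate
3 | 2-methoxyfuran | COc1ccco1 | starting material
4 | (5-bromo-2,2-dimethyl-1,3-benzodioxol-4-yl)lithium | [Li]c1c(Br)ccc2OC(C)(C)Oc12 | intermediate (not isolated)
5 | 4,5-didehydro-2,2-dimethyl-1,3-benzodioxole (aryne) | CC1(C)OC2=C(O1)C#CC=C2 | intermediate (not isolated)
6 | 9-methoxy-2,2-dimethyl-6,9-dihydro-6,9-epoxynaphtho[1,2-d][1,3]dioxole (racemic; methoxy on the bridgehead next to the oxygen-bearing ring carbon) | COC12C=CC(O1)c1ccc3OC(C)(C)Oc3c12 | intermediate (not isolated)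
7 | 9-methoxy-2,2-dimethylnaphtho[1,2-d][1,3]dioxol-6-ol | COc1ccc(O)c2ccc3OC(C)(C)Oc3c12 | intermediate
8 | 9,9-dimethoxy-2,2-dimethylnaphtho[1,2-d][1,3]dioxol-6(9H)-one | COC1(OC)C=CC(=O)c2ccc3OC(C)(C)Oc3c12 | intermediate
9 | 9,9-dimethoxy-2,2-dimethyl-8,9-dihydronaphtho[1,2-d][1,3]dioxol-6(7H)-one | COC1(OC)CCC(=O)c2ccc3OC(C)(C)Oc3c12 | intermediate
10 | potassium 9,9-dimethoxy-2,2-dimethyl-8,9-dihydronaphtho[1,2-d][1,3]dioxol-6-olate | COC1(OC)CC=C([O-])c2ccc3OC(C)(C)Oc3c12.[K+] | intermediate (not isolated)
11 | 9,9-dimethoxy-2,2-dimethyl-8,9-dihydronaphtho[1,2-d][1,3]dioxol-6-yl trifluoromethanesulfonate | COC1(OC)CC=C(OS(=O)(=O)C(F)(F)F)c2ccc3OC(C)(C)Oc3c12 | intermediate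
12 | 5-methoxynaphthalen-1-ol | COc1cccc2c(O)cccc12 | starting material
13 | 4-bromo-5-methoxynaphthalen-1-ol | COc1cccc2c(O)ccc(Br)c12 | intermediate
14 | 1-bromo-8-methoxy-4-(methoxymethoxy)naphthalene | COCOc1ccc(Br)c2c(OC)cccc12 | intermediate
15 | [8-methoxy-4-(methoxymethoxy)naphthalen-1-yl]lithium | [Li]c1ccc(OCOC)c2cccc(OC)c12 | intermediate (not isolated)
16 | 2-[8-methoxy-4-(methoxymethoxy)naphthalen-1-yl]-4,4,5,5-tetramethyl-1,3,2-dioxaborolane | COCOc1ccc(B2OC(C)(C)C(C)(C)O2)c2c(OC)cccc12 | intermediate
17 | 6-[8-methoxy-4-(methoxymethoxy)naphthalen-1-yl]-9,9-dimethoxy-2,2-dimethyl-8,9-dihydronaphtho[1,2-d][1,3]dioxole | COc1cccc2c(OCOC)ccc(C3=CCC(OC)(OC)c4c3ccc5OC(C)(C)Oc45)c12 | intermediate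
18 | (6S)-6-[8-methoxy-4-(methoxymethoxy)naphthalen-1-yl]-9,9-dimethoxy-2,2-dimethyl-6,7,8,9-tetrahydronaphtho[1,2-d][1,3]dioxole | COc1cccc2c(OCOC)ccc([C@@H]3CCC(OC)(OC)c4c3ccc5OC(C)(C)Oc45)c12 | intermediate
19 | (4S)-7,8-dihydroxy-4-(4-hydroxy-8-methoxynaphthalen-1-yl)-3,4-dihydronaphthalen-1(2H)-one | COc1cccc2c(O)ccc([C@@H]3CCC(=O)c4c3ccc(O)c4O)c12 | target

Total step count: 11. Longest linear sequence: 8 steps (steps 1–5 and 9–11).

**Steps most likely to fail**

Step 10. The twisted, peri-substituted naphthyl group next to the alkene may slow turnover and weaken facial discrimination, and acidic iridium hydrides may strip methanol from the allylic ketal and aromatise the ring. The stereocentre would then be made together with the C6–aryl bond by an enantioconvergent nickel-catalysed Negishi arylation of a racemic benzylic electrophile. This fallback sets out from 9 and 15 and comes back at 18. NaBH4 in MeOH would reduce 9 to racemic 9,9-dimethoxy-2,2-dimethyl-6,7,8,9-tetrahydronaphtho[1,2-d][1,3]dioxol-6-ol F1. MsCl/Et3N would convert it into 9,9-dimethoxy-2,2-dimethyl-6,7,8,9-tetrahydronaphtho[1,2-d][1,3]dioxol-6-yl methanesulfonate F2, used cold without isolation. F2 would be coupled with [8-methoxy-4-(methoxymethoxy)naphthalen-1-yl]zinc iodide F3 (from 15 and ZnI2) under NiBr2·diglyme and a chiral bis(oxazoline) ligand at low temperature. Both enantiomers of F2 should converge on 18 through a common benzylic radical.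

Step 2. Addition of the amide base to the aryne and metalation of the furan may consume the reactants, and the cycloaddition may lose part of its head-to-head preference. The same ring would then be built by a carbene complex (Dötz) benzannulation, in which the regiochemistry is fixed by construction because the carbene carbon becomes the methoxy-bearing carbon. This fallback sets out from 1 and comes back at 7. Ortho-lithiation of 1 with n-BuLi/TMEDA would give (2,2-dimethyl-1,3-benzodioxol-4-yl)lithium F4. Addition to Cr(CO)6 would give lithium pentacarbonyl[(2,2-dimethyl-1,3-benzodioxol-4-yl)(oxido)methylidene]chromate F5, and O-methylation with Me3OBF4 would give pentacarbonyl[(2,2-dimethyl-1,3-benzodioxol-4-yl)(methoxy)methylidene]chromium F6. Heating F6 with ethynyltrimethylsilane in THF, then decomplexation under CO (which returns Cr(CO)6), would give 9-methoxy-2,2-dimethyl-7-(trimethylsilyl)naphtho[1,2-d][1,3]dioxol-6-ol F7. Protodesilylation with CF3CO2H would give 7.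

Step 9. Protodeboronation of the peri-hindered boronate may outrun transmetalation. The aryl group would then be joined by carbonyl addition and dehydration instead of cross-coupling. This fallback sets out from 9 and 15 and comes back at 17. Addition of 15 to 9 at −78 °C would give the tertiary alcohol 6-[8-methoxy-4-(methoxymethoxy)naphthalen-1-yl]-9,9-dimethoxy-2,2-dimethyl-6,7,8,9-tetrahydronaphtho[1,2-d][1,3]dioxol-6-ol F8. Syn-elimination with methyl N-(triethylammoniosulfonyl)carbamate under neutral conditions would give 17 without loss of the ketal.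

**Further compounds**

F1 | step 10 | 9,9-dimethoxy-2,2-dimethyl-6,7,8,9-tetrahydronaphtho[1,2-d][1,3]dioxol-6-ol (racemic) | COC1(OC)CCC(O)c2ccc3OC(C)(C)Oc3c12
F2 | step 10 | 9,9-dimethoxy-2,2-dimethyl-6,7,8,9-tetrahydronaphtho[1,2-d][1,3]dioxol-6-yl methanesulfonate (racemic) | COC1(OC)CCC(OS(C)(=O)=O)c2ccc3OC(C)(C)Oc3c12
F3 | step 10 | [8-methoxy-4-(methoxymethoxy)naphthalen-1-yl]zinc iodide | COCOc1ccc([Zn]I)c2c(OC)cccc12
F4 | step 2 | (2,2-dimethyl-1,3-benzodioxol-4-yl)lithium | [Li]c1cccc2OC(C)(C)Oc12
F5 | step 2 | lithium pentacarbonyl[(2,2-dimethyl-1,3-benzodioxol-4-yl)(oxido)methylidene]chromate | [Li+].[O-]C(=[Cr](=C=O)(=C=O)(=C=O)(=C=O)=C=O)c1cccc2OC(C)(C)Oc12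
F6 | step 2 | pentacarbonyl[(2,2-dimethyl-1,3-benzodioxol-4-yl)(methoxy)methylidene]chromium | COC(=[Cr](=C=O)(=C=O)(=C=O)(=C=O)=C=O)c1cccc2OC(C)(C)Oc12
F7 | step 2 | 9-methoxy-2,2-dimethyl-7-(trimethylsilyl)naphtho[1,2-d][1,3]dioxol-6-ol | COc1cc([Si](C)(C)C)c(O)c2ccc3OC(C)(C)Oc3c12
F8 | step 9 | 6-[8-methoxy-4-(methoxymethoxy)naphthalen-1-yl]-9,9-dimethoxy-2,2-dimethyl-6,7,8,9-tetrahydronaphtho[1,2-d][1,3]dioxol-6-ol (racemic) | COc1cccc2c(OCOC)ccc(C3(O)CCC(OC)(OC)c4c3ccc5OC(C)(C)Oc45)c12
A1 | direct plan | methyl (2Z)-2-[2,3-bis(benzyloxy)benzoyl]-3-[4-(benzyloxy)-8-methoxynaphthalen-1-yl]prop-2-enoate | COC(=O)/C(C(=O)c1cccc(OCc2ccccc2)c1OCc1ccccc1)=C\c1ccc(OCc2ccccc2)c2cccc(OC)c12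
A2 | direct plan | methyl (2R,3S)-6,7-bis(benzyloxy)-3-[4-(benzyloxy)-8-methoxynaphthalen-1-yl]-1-oxo-2,3-dihydro-1H-indene-2-carboxylate | COc1cccc2c(OCc5ccccc5)ccc([C@@H]3[C@@H](C(=O)OC)C(=O)c4c3ccc(OCc5ccccc5)c4OCc5ccccc5)c12
A3 | direct plan | methyl (1S,2R)-5,6-bis(benzyloxy)-1-[4-(benzyloxy)-8-methoxynaphthalen-1-yl]-4-oxo-1,2,3,4-tetrahydronaphthalene-2-carboxylate | COc1cccc2c(OCc5ccccc5)ccc([C@@H]3[C@H](C(=O)OC)CC(=O)c4c3ccc(OCc5ccccc5)c4OCc5ccccc5)c12
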